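## Retrosynthetic overview

1. Feature: in coumarin A the benzene ring holds the central-ring carbon C1 at C8, between the C7 oxygen and the lactone oxygen on C8a, with the C5 methoxy group para to C8. This 2-alkyl-1,3,5-trioxygenated ring is the pattern obtained when a cyclobutenone and an alkynyl ether are fused into a phenol.
2. Key disconnection: the aryl C8–C8a and C6–C7 bonds of ring A, leading back to a C1-(silyloxyethynyl)cyclohexene that already carries the finished C6 side chain (coumarin B, protected carbinol) and to 3-methoxycyclobutenone. The pyranone ring of A follows by ortho-formylation and Wittig–lactonisation, then O7 silyl-to-methyl exchange and desilylation at C1′.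
3. The silyloxyalkyne comes from a terminal alkyne (acetylide oxidation), the C3 methyl from an enol triflate (Negishi coupling), and C1 from a trans-selective conjugate alkynylation of a 4-substituted 5,5-dimethylcyclohex-2-enone.
4. That enone comes by Stork–Danheiser transposition from the syn aldol of dimedone ethyl enol ether with 5,7-dimethoxycoumarin-8-carbaldehyde. A catalytic asymmetric Mukaiyama aldol sets C6 and C1′, and C6 then controls C1.
5. Ring order: coumarin B (bought) and the central carbocycle (from dimedone) are present from the start; the benzene ring of A is closed in the key step and its pyranone ring last.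

Key step: step 14

Remark (assumption): central-ring locants C1–C6 and C1′ (carbinol carbon) follow the target and coumarin locants are used for rings A and B. The ynol oxygen is carried as a triisopropylsilyl (TIPS) ether, because a methyl alkynyl ether on a secondary carbon has no established preparation that coumarin B would survive, and it is exchanged for methyl in step 17. 3-Ethoxycyclobut-2-en-1-one and ethynyltriisopropylsilane are taken as purchasable. TBS = tert-butyldimethylsilyl, TMS = trimethylsilyl.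

## Route

Step 1
Reactants: 1 dimedone
Product: 2 3-ethoxy-5,5-dimethylcyclohex-2-en-1-one
Conditions: EtOH, TsOH·H2O (cat.), toluene, reflux, Dean–Stark
Reagents that add atoms: ethanol CCO
Why: Acid-catalysed vinylogous esterification of the enolised symmetric 1,3-dione, driven by azeotropic removal of water; only one enol ether can form.

Step 2
Reactants: 2 3-ethoxy-5,5-dimethylcyclohex-2-en-1-one
Product: 4 [(5-ethoxy-3,3-dimethylcyclohexa-1,5-dien-1-yl)oxy]trimethylsilane, via lithium dienolate 3 (not isolated)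
Conditions: LDA, THF, −78 °C; TMSCl, −78 °C → rt
Reagents that add atoms: chlorotrimethylsilane C[Si](C)(C)Cl
Why: Kinetic deprotonation of the vinylogous ester takes the α′ proton (future C6) to give the cross-conjugated dienolate, and O-silylation gives the 2-silyloxydiene needed for a Mukaiyama aldol.

Step 3
Reactants: 5 5,7-dimethoxycoumarin
Product: 7 5,7-dimethoxy-2-oxo-2H-chromene-8-carbaldehyde, via iminium chloride 6 (not isolated)
Conditions: POCl3, DMF, 0 → 70 °C; then ice–water
Reagents that add atoms: N,N-dimethylformamide CN(C)C=O; water O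
Why: Vilsmeier–Haack formylation of the electron-rich arene; C8 (para to the 5-methoxy group and flanked by only one methoxy group) should react in preference to C6, and any C6 aldehyde is removed by crystallisation.

Step 4
Reactants: 4 silyl dienol ether; 7 coumarin aldehyde
Product: 9 syn aldol (6R)-6-[(R)-(5,7-dimethoxy-2-oxo-2H-chromen-8-yl)(hydroxy)methyl]-3-ethoxy-5,5-dimethylcyclohex-2-en-1-one, via trimethylsilyl ether 8 (not isolated)
Conditions: (S)-2-butyl-4-(1H-indol-3-ylmethyl)-3-tosyl-1,3,2-oxazaborolidin-5-one (20 mol%), EtCN, −78 °C; then 1 M HCl, THF, 0 °C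
Reagents that add atoms: none
Why: Catalytic enantioselective Mukaiyama aldol: the boron Lewis acid binds the aldehyde and leaves its Re face open to C6 of the enol silane (giving (R)-C1′), and the open antiperiplanar transition state of a ring-fixed (E)-enol silane should give the syn adduct (6R); the sense of induction is to be confirmed on a test scale and the enantiomeric catalyst used if it is reversed.

Step 5
Reactants: 9 syn aldol
Product: 10 (6R)-6-[(R)-(tert-butyldimethylsilyloxy)(5,7-dimethoxy-2-oxo-2H-chromen-8-yl)methyl]-3-ethoxy-5,5-dimethylcyclohex-2-en-1-one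
Conditions: TBSOTf, 2,6-lutidine, CH2Cl2, −78 → 0 °C
Reagents that add atoms: tert-butyldimethylsilyl trifluoromethanesulfonate CC(C)(C)[Si](C)(C)OS(=O)(=O)C(F)(F)F
Why: Silylation of the hindered, ionisable benzylic alcohol with a silyl triflate under buffered conditions; the ether blocks retro-aldol cleavage and enlarges the C6 substituent that directs step 7.

Step 6
Reactants: 10 silyl-protected aldol
Product: 12 (4R)-4-[(R)-(tert-butyldimethylsilyloxy)(5,7-dimethoxy-2-oxo-2H-chromen-8-yl)methyl]-5,5-dimethylcyclohex-2-en-1-one, via allylic alcohol 11 (not isolated)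
Conditions: NaBH4, CeCl3·7H2O, MeOH–THF, 0 °C; then 1 M HCl, THF, 0 °C
Reagents that add atoms: water O
Why: Luche 1,2-reduction of the vinylogous ester carbonyl (the electron-rich lactone is not expected to be reduced at 0 °C) followed by Stork–Danheiser transposition, in which acid ionises allylic alcohol 11 and hydrolyses the enol ether, moving the carbonyl to C3 and the alkene to C1=C2 without touching C6 or C1′.

Step 7
Reactants: 12 enone; 13 ethynyltriisopropylsilane
Product: 16 8-[(R)-(tert-butyldimethylsilyloxy){(1R,2R)-4-(tert-butyldimethylsilyloxy)-6,6-dimethyl-2-[(triisopropylsilyl)ethynyl]cyclohex-3-en-1-yl}methyl]-5,7-dimethoxy-2H-chromen-2-one, via lithium acetylide 14 (not isolated), via alkynylzinc bromide 15 (not isolated)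
Conditions: 13, n-BuLi, THF, −78 °C; ZnBr2, 0 °C; then 12, TBSOTf, Et2O–THF, −40 °C
Reagents that add atoms: tert-butyldimethylsilyl trifluoromethanesulfonate CC(C)(C)[Si](C)(C)OS(=O)(=O)C(F)(F)F
Why: Silyl-triflate-promoted conjugate addition of an alkynylzinc halide to an enone: the slim alkynyl group adds to C1 of the O-silylated enone anti to the large C6 substituent (axial attack on the conformer with that group pseudoaxial), which sets the 1,6-trans relationship, and the enolate is held regiospecifically as its silyl enol ether; the organozinc does not attack the lactone.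

Step 8
Reactants: 16 silyl enol ether
Product: 18 (3R,4R)-4-[(R)-(tert-butyldimethylsilyloxy)(5,7-dimethoxy-2-oxo-2H-chromen-8-yl)methyl]-5,5-dimethyl-3-[(triisopropylsilyl)ethynyl]cyclohex-1-en-1-yl trifluoromethanesulfonate, via cesium enolate 17 (not isolated)
Conditions: CsF, PhNTf2, DME, rt
Reagents that add atoms: N-phenylbis(trifluoromethanesulfonimide) O=S(=O)(N(c1ccccc1)S(=O)(=O)C(F)(F)F)C(F)(F)F
Why: Fluoride cleaves only the enol Si–O bond (an enolate is a far better leaving group than the hindered secondary alkoxide, and the C-silyl group resists CsF) and the enolate is O-triflated, fixing the C2=C3 enol triflate.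

Step 9
Reactants: 18 enol triflate
Product: 19 8-[(R)-(tert-butyldimethylsilyloxy){(1R,2S)-4,6,6-trimethyl-2-[(triisopropylsilyl)ethynyl]cyclohex-3-en-1-yl}methyl]-5,7-dimethoxy-2H-chromen-2-one
Conditions: MeZnCl, Pd(PPh3)4 (5 mol%), THF, 50 °C
Reagents that add atoms: methylzinc chloride C[Zn]Cl
Why: Negishi coupling: zerovalent palladium inserts into the alkenyl C–OTf bond and methyl is transferred from zinc, giving the C3 methyl alkene; the organozinc tolerates the lactone and the silyl groups.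

Step 10
Reactants: 19 C-silyl alkyne
Product: 20 8-{(R)-(tert-butyldimethylsilyloxy)[(1R,2S)-2-ethynyl-4,6,6-trimethylcyclohex-3-en-1-yl]methyl}-5,7-dimethoxy-2H-chromen-2-one
Conditions: TBAF (1.1 equiv), THF, 0 °C
Reagents that add atoms: none
Why: Fluoride-induced protodesilylation of the alkynylsilane, which should be much faster than cleavage of the hindered secondary silyl ether at 0 °C with near-stoichiometric fluoride.

Step 11
Reactants: 20 terminal alkyne
Product: 23 8-[(R)-(tert-butyldimethylsilyloxy){(1R,2S)-4,6,6-trimethyl-2-[(triisopropylsilyloxy)ethynyl]cyclohex-3-en-1-yl}methyl]-5,7-dimethoxy-2H-chromen-2-one, via lithium acetylide 21 (not isolated), via lithium ynolate 22 (not isolated)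
Conditions: LiHMDS (2.1 equiv), THF, −78 °C; t-BuOOH (decane), −78 → 0 °C; TIPSOTf, −78 °C
Reagents that add atoms: tert-butyl hydroperoxide CC(C)(C)OO; triisopropylsilyl trifluoromethanesulfonate CC(C)[Si](OS(=O)(=O)C(F)(F)F)(C(C)C)C(C)C
Why: Oxidation of a lithium acetylide to the ynolate with lithium tert-butyl peroxide and O-silylation with a bulky silyl triflate, the standard route from terminal alkynes to silyloxyalkynes; only the alkyne C–H is acidic towards LiHMDS (C1–H is untouched), and the lactone of ring B, deactivated by two methoxy groups and hindered at C4 by the peri methoxy group, should outlast the peroxide at or below 0 °C.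

Step 12
Reactants: 24 3-ethoxycyclobut-2-en-1-one
Product: 25 cyclobutane-1,3-dione
Conditions: 1 M HCl, 0 °C → rt; freeze-dry
Reagents that add atoms: water O
Why: Acid hydrolysis of the vinylogous ester to the strongly acidic dione, which is used at once.

Step 13
Reactants: 25 cyclobutane-1,3-dione
Product: 26 3-methoxycyclobut-2-en-1-one
Conditions: CH2N2, Et2O, 0 °C
Reagents that add atoms: diazomethane C=[N+]=[N-]
Why: O-Methylation of the acidic enol with diazomethane; the two oxygens of the symmetric dione are equivalent, so a single enol ether results.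

Step 14
Reactants: 23 silyloxyalkyne; 26 3-methoxycyclobut-2-en-1-one
Product: 31 phenol 8-[(R)-(tert-butyldimethylsilyloxy){(1R,2S)-2-[2-hydroxy-4-methoxy-6-(triisopropylsilyloxy)phenyl]-4,6,6-trimethylcyclohex-3-en-1-yl}methyl]-5,7-dimethoxy-2H-chromen-2-one, via vinylketene 27 (not isolated), via vinylcyclobutenone 28 (not isolated), via dienylketene 29 (not isolated), via cyclohexadienone 30 (not isolated)
Conditions: toluene, 80 °C then 110 °C
Reagents that add atoms: none
Why: Danheiser benzannulation, known for cyclobutenones with trialkylsilyloxyalkynes (the 3-alkoxy group on the cyclobutenone is the only extension): 26 opens by 4π-electrocyclic ring opening to vinylketene 27, whose carbonyl carbon bonds to the nucleophilic, C1-bearing alkyne carbon of 23 and whose α-carbon bonds to the oxygen-bearing alkyne carbon in a regiospecific [2+2] cycloaddition, giving 28 with the new C8–C8a and C6–C7 bonds (coumarin A locants). 28 opens reversibly (4π; only the isomer with the methoxyvinyl group turned inward goes on) to dienylketene 29, which closes the benzene ring by 6π-electrocyclisation (C8a–C4a bond) to dienone 30 and tautomerises to phenol 31. The ring is closed pericyclically, so the hindered aryl–C1 bond is never made by substitution and no stereocentre is formed; C1 keeps its configuration because its C–H is not acidic under neutral heating. The selectivity needed is regiochemical: C1 must end between the two ring oxygens with the cyclobutenone methoxy group para to it, and this is secured by the polarity of the ynol ether (β-carbon nucleophilic) against the ketene (carbonyl carbon electrophilic); which of the two flanking oxygens is free is immaterial, since both become ring A oxygens. Coumarin B, both silyl ethers and the trisubstituted alkene are inert to neutral heating.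

Step 15
Reactants: 31 phenol
Product: 32 3-[(1S,6R)-6-{(R)-(tert-butyldimethylsilyloxy)(5,7-dimethoxy-2-oxo-2H-chromen-8-yl)methyl}-3,5,5-trimethylcyclohex-2-en-1-yl]-2-hydroxy-6-methoxy-4-(triisopropylsilyloxy)benzaldehyde
Conditions: MgCl2, Et3N, (CH2O)n, MeCN, reflux
Reagents that add atoms: formaldehyde (as paraformaldehyde) C=O
Why: Magnesium-mediated ortho-formylation of a phenol (Casnati–Skattebøl): coordination of magnesium to the phenol oxygen delivers formaldehyde only to the one free ortho carbon (C4a) and a second formaldehyde accepts hydride; a silyl shift between the two ring A oxygens would be without consequence because they are related by the local symmetry of the ring.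

Step 16
Reactants: 32 salicylaldehyde
Product: 34 8-[(1S,6R)-6-{(R)-(tert-butyldimethylsilyloxy)(5,7-dimethoxy-2-oxo-2H-chromen-8-yl)methyl}-3,5,5-trimethylcyclohex-2-en-1-yl]-5-methoxy-7-(triisopropylsilyloxy)-2H-chromen-2-one, via ethyl cinnamate 33 (not isolated)
Conditions: Ph3P=CHCO2Et, PhNEt2, 210 °C
Reagents that add atoms: ethyl (triphenylphosphoranylidene)acetate CCOC(=O)C=P(c1ccccc1)(c1ccccc1)c1ccccc1
Why: Wittig olefination of the salicylaldehyde with the stabilised ylide and thermal E/Z equilibration of the cinnamate; the Z ester lactonises onto the phenol with loss of ethanol and closes the pyranone ring of coumarin A.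

Step 17
Reactants: 34 7-silyloxy coumarin
Product: 36 8-[(1S,6R)-6-{(R)-(tert-butyldimethylsilyloxy)(5,7-dimethoxy-2-oxo-2H-chromen-8-yl)methyl}-3,5,5-trimethylcyclohex-2-en-1-yl]-5,7-dimethoxy-2H-chromen-2-one, via cesium phenoxide 35 (not isolated)
Conditions: CsF, MeI, DMF, rt
Reagents that add atoms: iodomethane CI
Why: Fluoride cleaves the aryl silyl ether (far more labile than the hindered alkyl silyl ether) and the phenoxide is methylated in the same flask (Williamson ether synthesis), giving the 7-methoxy group.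

Step 18
Reactants: 36 silyl-protected bis-coumarin
Product: 37 IN0553, 8-[(1S,6R)-6-{(R)-(5,7-dimethoxy-2-oxo-2H-chromen-8-yl)(hydroxy)methyl}-3,5,5-trimethylcyclohex-2-en-1-yl]-5,7-dimethoxy-2H-chromen-2-one
Conditions: HF·pyridine, pyridine, THF, 0 °C → rt
Reagents that add atoms: none
Why: Fluoride-mediated cleavage of the secondary silyl ether under buffered conditions that should not ionise the electron-rich benzylic alcohol, so C1′ is untouched.

## Compound list

1 | dimedone (5,5-dimethylcyclohexane-1,3-dione) | CC1(C)CC(=O)CC(=O)C1 | starting material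
2 | 3-ethoxy-5,5-dimethylcyclohex-2-en-1-one | CCOC1=CC(=O)CC(C)(C)C1 | intermediate
3 | lithium 5-ethoxy-3,3-dimethylcyclohexa-1,5-dien-1-olate | [Li+].CCOC1=CC([O-])=CC(C)(C)C1 | intermediate (not isolated)
4 | [(5-ethoxy-3,3-dimethylcyclohexa-1,5-dien-1-yl)oxy]trimethylsilane | CCOC1=CC(O[Si](C)(C)C)=CC(C)(C)C1 | intermediate
5 | 5,7-dimethoxycoumarin | COc1cc(OC)c2ccc(=O)oc2c1 | starting material
6 | N-[(5,7-dimethoxy-2-oxo-2H-chromen-8-yl)methylidene]-N-methylmethanaminium chloride | C[N+](C)=Cc1c(OC)cc(OC)c2ccc(=O)oc12.[Cl-] | intermediate (not isolated)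
7 | 5,7-dimethoxy-2-oxo-2H-chromene-8-carbaldehyde | O=Cc1c(OC)cc(OC)c2ccc(=O)oc12 | intermediate
8 | (6R)-6-[(R)-(5,7-dimethoxy-2-oxo-2H-chromen-8-yl)(trimethylsilyloxy)methyl]-3-ethoxy-5,5-dimethylcyclohex-2-en-1-one | CCOC1=CC(=O)[C@@H]([C@@H](O[Si](C)(C)C)c2c(OC)cc(OC)c3ccc(=O)oc23)C(C)(C)C1 | intermediate (not isolated)
9 | (6R)-6-[(R)-(5,7-dimethoxy-2-oxo-2H-chromen-8-yl)(hydroxy)methyl]-3-ethoxy-5,5-dimethylcyclohex-2-en-1-one (syn aldol) | CCOC1=CC(=O)[C@@H]([C@@H](O)c2c(OC)cc(OC)c3ccc(=O)oc23)C(C)(C)C1 | intermediate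
10 | (6R)-6-[(R)-(tert-butyldimethylsilyloxy)(5,7-dimethoxy-2-oxo-2H-chromen-8-yl)methyl]-3-ethoxy-5,5-dimethylcyclohex-2-en-1-one | CCOC1=CC(=O)[C@@H]([C@@H](O[Si](C)(C)C(C)(C)C)c2c(OC)cc(OC)c3ccc(=O)oc23)C(C)(C)C1 | intermediate
11 | allylic alcohol from 1,2-reduction of 10 (ring carbinol as a mixture of epimers; C6 and C1′ as in 10) | CCOC1=CC(O)[C@@H]([C@@H](O[Si](C)(C)C(C)(C)C)c2c(OC)cc(OC)c3ccc(=O)oc23)C(C)(C)C1 | intermediate (not isolated)
12 | (4R)-4-[(R)-(tert-butyldimethylsilyloxy)(5,7-dimethoxy-2-oxo-2H-chromen-8-yl)methyl]-5,5-dimethylcyclohex-2-en-1-one | O=C1C=C[C@@H]([C@@H](O[Si](C)(C)C(C)(C)C)c2c(OC)cc(OC)c3ccc(=O)oc23)C(C)(C)C1 | intermediate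
13 | ethynyltriisopropylsilane | C#C[Si](C(C)C)(C(C)C)C(C)C | starting material
14 | lithium (triisopropylsilyl)acetylide | [Li]C#C[Si](C(C)C)(C(C)C)C(C)C | intermediate (not isolated)
15 | [(triisopropylsilyl)ethynyl]zinc bromide | Br[Zn]C#C[Si](C(C)C)(C(C)C)C(C)C | intermediate (not isolated)
16 | 8-[(R)-(tert-butyldimethylsilyloxy){(1R,2R)-4-(tert-butyldimethylsilyloxy)-6,6-dimethyl-2-[(triisopropylsilyl)ethynyl]cyclohex-3-en-1-yl}methyl]-5,7-dimethoxy-2H-chromen-2-one (alkynyl trans to the side chain) | CC(C)[Si](C(C)C)(C(C)C)C#C[C@H]1C=C(O[Si](C)(C)C(C)(C)C)CC(C)(C)[C@@H]1[C@@H](O[Si](C)(C)C(C)(C)C)c1c(OC)cc(OC)c2ccc(=O)oc12 | intermediate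
17 | cesium enolate of 16 (C3–O−, C2=C3; stereocentres as in 16) | [Cs+].CC(C)[Si](C(C)C)(C(C)C)C#C[C@H]1C=C([O-])CC(C)(C)[C@@H]1[C@@H](O[Si](C)(C)C(C)(C)C)c1c(OC)cc(OC)c2ccc(=O)oc12 | intermediate (not isolated)
18 | (3R,4R)-4-[(R)-(tert-butyldimethylsilyloxy)(5,7-dimethoxy-2-oxo-2H-chromen-8-yl)methyl]-5,5-dimethyl-3-[(triisopropylsilyl)ethynyl]cyclohex-1-en-1-yl trifluoromethanesulfonate | CC(C)[Si](C(C)C)(C(C)C)C#C[C@H]1C=C(OS(=O)(=O)C(F)(F)F)CC(C)(C)[C@@H]1[C@@H](O[Si](C)(C)C(C)(C)C)c1c(OC)cc(OC)c2ccc(=O)oc12 | intermediate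
19 | 8-[(R)-(tert-butyldimethylsilyloxy){(1R,2S)-4,6,6-trimethyl-2-[(triisopropylsilyl)ethynyl]cyclohex-3-en-1-yl}methyl]-5,7-dimethoxy-2H-chromen-2-one | CC(C)[Si](C(C)C)(C(C)C)C#C[C@H]1C=C(C)CC(C)(C)[C@@H]1[C@@H](O[Si](C)(C)C(C)(C)C)c1c(OC)cc(OC)c2ccc(=O)oc12 | intermediate
20 | 8-{(R)-(tert-butyldimethylsilyloxy)[(1R,2S)-2-ethynyl-4,6,6-trimethylcyclohex-3-en-1-yl]methyl}-5,7-dimethoxy-2H-chromen-2-one | C#C[C@H]1C=C(C)CC(C)(C)[C@@H]1[C@@H](O[Si](C)(C)C(C)(C)C)c1c(OC)cc(OC)c2ccc(=O)oc12 | intermediate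
21 | lithium acetylide of 20 | [Li]C#C[C@H]1C=C(C)CC(C)(C)[C@@H]1[C@@H](O[Si](C)(C)C(C)(C)C)c1c(OC)cc(OC)c2ccc(=O)oc12 | intermediate (not isolated)
22 | lithium ynolate from 21 | [Li+].[O-]C#C[C@H]1C=C(C)CC(C)(C)[C@@H]1[C@@H](O[Si](C)(C)C(C)(C)C)c1c(OC)cc(OC)c2ccc(=O)oc12 | intermediate (not isolated)
23 | 8-[(R)-(tert-butyldimethylsilyloxy){(1R,2S)-4,6,6-trimethyl-2-[(triisopropylsilyloxy)ethynyl]cyclohex-3-en-1-yl}methyl]-5,7-dimethoxy-2H-chromen-2-one (key-step precursor) | CC(C)[Si](C(C)C)(C(C)C)OC#C[C@H]1C=C(C)CC(C)(C)[C@@H]1[C@@H](O[Si](C)(C)C(C)(C)C)c1c(OC)cc(OC)c2ccc(=O)oc12 | intermediate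
24 | 3-ethoxycyclobut-2-en-1-one | CCOC1=CC(=O)C1 | starting material
25 | cyclobutane-1,3-dione | O=C1CC(=O)C1 | intermediate
26 | 3-methoxycyclobut-2-en-1-one | COC1=CC(=O)C1 | intermediate
27 | 3-methoxybuta-1,3-dien-1-one (vinylketene) | COC(=C)C=C=O | intermediate (not isolated)
28 | 4-(1-methoxyethenyl)-3-(triisopropylsilyloxy)cyclobut-2-en-1-one carrying C1 of the central ring at its C2 (C4 epimers; side chain as in 23) | COC(=C)C1C(=O)C([C@H]2C=C(C)CC(C)(C)[C@@H]2[C@@H](O[Si](C)(C)C(C)(C)C)c2c(OC)cc(OC)c3ccc(=O)oc23)=C1O[Si](C(C)C)(C(C)C)C(C)C | intermediate (not isolated)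
29 | dienylketene from ring opening of 28 (methoxyvinyl group cis to the ketene carbon) | COC(=C)/C=C(O[Si](C(C)C)(C(C)C)C(C)C)\C(=C=O)[C@H]1C=C(C)CC(C)(C)[C@@H]1[C@@H](O[Si](C)(C)C(C)(C)C)c1c(OC)cc(OC)c2ccc(=O)oc12 | intermediate (not isolated)
30 | 5-methoxy-3-(triisopropylsilyloxy)cyclohexa-2,4-dien-1-one carrying C1 of the central ring at its C2 | COC1=CC(O[Si](C(C)C)(C(C)C)C(C)C)=C(C(=O)C1)[C@H]1C=C(C)CC(C)(C)[C@@H]1[C@@H](O[Si](C)(C)C(C)(C)C)c1c(OC)cc(OC)c2ccc(=O)oc12 | intermediate (not isolated)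
31 | 8-[(R)-(tert-butyldimethylsilyloxy){(1R,2S)-2-[2-hydroxy-4-methoxy-6-(triisopropylsilyloxy)phenyl]-4,6,6-trimethylcyclohex-3-en-1-yl}methyl]-5,7-dimethoxy-2H-chromen-2-one (key-step product) | COc1cc(O)c([C@H]2C=C(C)CC(C)(C)[C@@H]2[C@@H](O[Si](C)(C)C(C)(C)C)c2c(OC)cc(OC)c3ccc(=O)oc23)c(O[Si](C(C)C)(C(C)C)C(C)C)c1 | intermediate
32 | 3-[(1S,6R)-6-{(R)-(tert-butyldimethylsilyloxy)(5,7-dimethoxy-2-oxo-2H-chromen-8-yl)methyl}-3,5,5-trimethylcyclohex-2-en-1-yl]-2-hydroxy-6-methoxy-4-(triisopropylsilyloxy)benzaldehyde | COc1cc(O[Si](C(C)C)(C(C)C)C(C)C)c([C@H]2C=C(C)CC(C)(C)[C@@H]2[C@@H](O[Si](C)(C)C(C)(C)C)c2c(OC)cc(OC)c3ccc(=O)oc23)c(O)c1C=O | intermediate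
33 | ethyl (E)-cinnamate from 32 (acrylate in place of the formyl group) | CCOC(=O)/C=C/c1c(OC)cc(O[Si](C(C)C)(C(C)C)C(C)C)c([C@H]2C=C(C)CC(C)(C)[C@@H]2[C@@H](O[Si](C)(C)C(C)(C)C)c2c(OC)cc(OC)c3ccc(=O)oc23)c1O | intermediate (not isolated)
34 | 8-[(1S,6R)-6-{(R)-(tert-butyldimethylsilyloxy)(5,7-dimethoxy-2-oxo-2H-chromen-8-yl)methyl}-3,5,5-trimethylcyclohex-2-en-1-yl]-5-methoxy-7-(triisopropylsilyloxy)-2H-chromen-2-one | COc1cc(O[Si](C(C)C)(C(C)C)C(C)C)c([C@H]2C=C(C)CC(C)(C)[C@@H]2[C@@H](O[Si](C)(C)C(C)(C)C)c2c(OC)cc(OC)c3ccc(=O)oc23)c2oc(=O)ccc12 | intermediate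
35 | cesium 7-phenoxide from 34 | [Cs+].COc1cc([O-])c([C@H]2C=C(C)CC(C)(C)[C@@H]2[C@@H](O[Si](C)(C)C(C)(C)C)c2c(OC)cc(OC)c3ccc(=O)oc23)c2oc(=O)ccc12 | intermediate (not isolated)
36 | 8-[(1S,6R)-6-{(R)-(tert-butyldimethylsilyloxy)(5,7-dimethoxy-2-oxo-2H-chromen-8-yl)methyl}-3,5,5-trimethylcyclohex-2-en-1-yl]-5,7-dimethoxy-2H-chromen-2-one | COc1cc(OC)c2ccc(=O)oc2c1[C@H]1C=C(C)CC(C)(C)[C@@H]1[C@@H](O[Si](C)(C)C(C)(C)C)c1c(OC)cc(OC)c2ccc(=O)oc12 | intermediate
37 | IN0553, 8-[(1S,6R)-6-{(R)-(5,7-dimethoxy-2-oxo-2H-chromen-8-yl)(hydroxy)methyl}-3,5,5-trimethylcyclohex-2-en-1-yl]-5,7-dimethoxy-2H-chromen-2-one | COc1cc(OC)c2ccc(=O)oc2c1[C@H]1C=C(C)CC(C)(C)[C@@H]1[C@@H](O)c1c(OC)cc(OC)c2ccc(=O)oc12 | target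

## Step count and risks

Total step count: 18. Longest linear sequence: 15 (steps 1, 2, 4–11, 14–18).

The three steps most likely to fail:

Step 14 (key step). The electron-rich 3-methoxycyclobutenone may open too slowly at temperatures the silyloxyalkyne tolerates, so that the alkyne is lost to hydrolysis or to a 1,3-silyl shift before the vinylketene captures it. The vinylketene may also acylate the phenol of 31 as it forms; that part is handled by a brief K2CO3/MeOH treatment of the crude product. Fallback: the same vinylketene 27 is generated at room temperature by Wolff rearrangement instead of ring opening. Commercial 3,3-dimethoxybutan-2-one is heated with catalytic TsOH to lose methanol and give 3-methoxybut-3-en-2-one F1. F1 is trifluoroacetylated (LiHMDS, CF3CO2CH2CF3, THF, −78 °C) to 1,1,1-trifluoro-5-methoxyhex-5-ene-2,4-dione F2, and detrifluoroacetylative diazo transfer (MsN3, Et3N, H2O, MeCN) gives 1-diazo-3-methoxybut-3-en-2-one F3. Irradiation of F3 with 23 in toluene at about 420 nm (outside the absorption of coumarin B) releases N2 and 27, which is trapped by 23 as in step 14; warming to 80 °C completes the electrocyclic steps. The fallback sets out from 23 and returns to the route at 31.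

Step 4. Facial selectivity and syn/anti control may erode, because the aldehyde carries two ortho oxygen substituents and the lactone carbonyl competes for the boron Lewis acid, which lets an uncatalysed or silyl-cation-catalysed pathway take over. Fallback: the stereochemistry is secured by a traceless chiral alkoxy group and separation rather than by a catalyst. Dimedone 1 and (1R,2S,5R)-menthol (TsOH, toluene, Dean–Stark) give 3-[(1R,2S,5R)-menthyloxy]-5,5-dimethylcyclohex-2-en-1-one F4. LDA gives lithium dienolate F5 and ClTi(OiPr)3 the triisopropoxytitanium dienolate F6, a type of enolate that favours syn adducts of cyclic ketones irrespective of enolate geometry. Addition to 7 should give the (6R,1′R) syn aldol F7 and its (6S,1′S) syn diastereomer F8, which are diastereomers through the menthyl group and are separated by chromatography or crystallisation, at the cost of at most half the material. F7 is silylated as in step 5 to silyl ether F9, and the conditions of step 6 (allylic alcohol F10 in the flask) expel menthol. The fallback sets out from 1 and 7 and returns to the route at 12.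

Step 11. The peroxide anion or the ynolate may attack the lactone of coumarin B, or oxygen transfer to the acetylide may stay incomplete. Fallback: the ynol oxygen is brought in with the two-carbon unit instead of being added to it. Lithium methoxyacetylide F11 is generated from chloroacetaldehyde dimethyl acetal with LiNEt2 (3 equiv, THF, 0 °C) and transmetalated with ZnBr2 to (methoxyethynyl)zinc bromide F12. F12 is added to 12 with TBSOTf as in step 7, an untested extension of that reaction to an alkoxyethynylzinc reagent, to give silyl enol ether F13. CsF/PhNTf2 gives enol triflate F14 and MeZnCl/Pd(PPh3)4 the methyl alkynyl ether F15, in which the oxygen already carries its final methyl group and coumarin B has met neither peroxide nor strong base. F15 and 26 are heated as in step 14 to give phenol F16, formylation as in step 15 gives salicylaldehyde F17, and the Wittig–lactonisation of step 16, through ethyl cinnamate F18, closes ring A. The fallback sets out from 12 and returns to the route at 36; steps 10, 11 and 17 are then not needed.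

## Further compounds

F1 | step 14 | 3-methoxybut-3-en-2-one | CC(=O)C(=C)OC
F2 | step 14 | 1,1,1-trifluoro-5-methoxyhex-5-ene-2,4-dione | COC(=C)C(=O)CC(=O)C(F)(F)F
F3 | step 14 | 1-diazo-3-methoxybut-3-en-2-one | COC(=C)C(=O)C=[N+]=[N-]
F4 | step 4 | 3-[(1R,2S,5R)-menthyloxy]-5,5-dimethylcyclohex-2-en-1-one | C[C@@H]1CC[C@H]([C@@H](C1)OC1=CC(=O)CC(C)(C)C1)C(C)C
F5 | step 4 | lithium dienolate of F4 | [Li+].C[C@@H]1CC[C@H]([C@@H](C1)OC1=CC([O-])=CC(C)(C)C1)C(C)C
F6 | step 4 | triisopropoxytitanium dienolate of F4 | C[C@@H]1CC[C@H]([C@@H](C1)OC1=CC(O[Ti](OC(C)C)(OC(C)C)OC(C)C)=CC(C)(C)C1)C(C)C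
F7 | step 4 | (6R)-6-[(R)-(5,7-dimethoxy-2-oxo-2H-chromen-8-yl)(hydroxy)methyl]-3-[(1R,2S,5R)-menthyloxy]-5,5-dimethylcyclohex-2-en-1-one | C[C@@H]1CC[C@H]([C@@H](C1)OC1=CC(=O)[C@@H]([C@@H](O)c2c(OC)cc(OC)c3ccc(=O)oc23)C(C)(C)C1)C(C)C
F8 | step 4 | (6S)-6-[(S)-(5,7-dimethoxy-2-oxo-2H-chromen-8-yl)(hydroxy)methyl]-3-[(1R,2S,5R)-menthyloxy]-5,5-dimethylcyclohex-2-en-1-one | C[C@@H]1CC[C@H]([C@@H](C1)OC1=CC(=O)[C@H]([C@H](O)c2c(OC)cc(OC)c3ccc(=O)oc23)C(C)(C)C1)C(C)C
F9 | step 4 | tert-butyldimethylsilyl ether of F7 | C[C@@H]1CC[C@H]([C@@H](C1)OC1=CC(=O)[C@@H]([C@@H](O[Si](C)(C)C(C)(C)C)c2c(OC)cc(OC)c3ccc(=O)oc23)C(C)(C)C1)C(C)C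
F10 | step 4 | allylic alcohol from 1,2-reduction of F9 (ring carbinol epimers) | C[C@@H]1CC[C@H]([C@@H](C1)OC1=CC(O)[C@@H]([C@@H](O[Si](C)(C)C(C)(C)C)c2c(OC)cc(OC)c3ccc(=O)oc23)C(C)(C)C1)C(C)C
F11 | step 11 | lithium methoxyacetylide | [Li]C#COC
F12 | step 11 | (methoxyethynyl)zinc bromide | Br[Zn]C#COC
F13 | step 11 | 8-[(R)-(tert-butyldimethylsilyloxy){(1R,2R)-4-(tert-butyldimethylsilyloxy)-2-(methoxyethynyl)-6,6-dimethylcyclohex-3-en-1-yl}methyl]-5,7-dimethoxy-2H-chromen-2-one | COC#C[C@H]1C=C(O[Si](C)(C)C(C)(C)C)CC(C)(C)[C@@H]1[C@@H](O[Si](C)(C)C(C)(C)C)c1c(OC)cc(OC)c2ccc(=O)oc12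
F14 | step 11 | (3R,4R)-4-[(R)-(tert-butyldimethylsilyloxy)(5,7-dimethoxy-2-oxo-2H-chromen-8-yl)methyl]-3-(methoxyethynyl)-5,5-dimethylcyclohex-1-en-1-yl trifluoromethanesulfonate | COC#C[C@H]1C=C(OS(=O)(=O)C(F)(F)F)CC(C)(C)[C@@H]1[C@@H](O[Si](C)(C)C(C)(C)C)c1c(OC)cc(OC)c2ccc(=O)oc12
F15 | step 11 | 8-{(R)-(tert-butyldimethylsilyloxy)[(1R,2S)-2-(methoxyethynyl)-4,6,6-trimethylcyclohex-3-en-1-yl]methyl}-5,7-dimethoxy-2H-chromen-2-one | COC#C[C@H]1C=C(C)CC(C)(C)[C@@H]1[C@@H](O[Si](C)(C)C(C)(C)C)c1c(OC)cc(OC)c2ccc(=O)oc12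
F16 | step 11 | 8-{(R)-(tert-butyldimethylsilyloxy)[(1R,2S)-2-(2-hydroxy-4,6-dimethoxyphenyl)-4,6,6-trimethylcyclohex-3-en-1-yl]methyl}-5,7-dimethoxy-2H-chromen-2-one | COc1cc(OC)cc(O)c1[C@H]1C=C(C)CC(C)(C)[C@@H]1[C@@H](O[Si](C)(C)C(C)(C)C)c1c(OC)cc(OC)c2ccc(=O)oc12
F17 | step 11 | 3-[(1S,6R)-6-{(R)-(tert-butyldimethylsilyloxy)(5,7-dimethoxy-2-oxo-2H-chromen-8-yl)methyl}-3,5,5-trimethylcyclohex-2-en-1-yl]-2-hydroxy-4,6-dimethoxybenzaldehyde | COc1cc(OC)c(C=O)c(O)c1[C@H]1C=C(C)CC(C)(C)[C@@H]1[C@@H](O[Si](C)(C)C(C)(C)C)c1c(OC)cc(OC)c2ccc(=O)oc12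
F18 | step 11 | ethyl (E)-cinnamate from F17 | CCOC(=O)/C=C/c1c(OC)cc(OC)c([C@H]2C=C(C)CC(C)(C)[C@@H]2[C@@H](O[Si](C)(C)C(C)(C)C)c2c(OC)cc(OC)c3ccc(=O)oc23)c1O
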